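**Retrosynthetic overview**
- Last disconnection: the aryl C–O bond of the catechol 3-OH. It is installed by ortho C–H hydroxylation of the 4-hydroxyphenyl ketone (key step, new method).
- The saturated C7 chain comes from hydrogenation of an enynone (C1=C2 and C6≡C7).
- The enynone comes from a Claisen–Schmidt condensation (C1=C2) of syringaldehyde with 6-(4-hydroxyphenyl)hex-5-yn-2-one.
- The alkynyl ketone comes from a Sonogashira coupling (C7–aryl) of 4-iodophenol with hex-5-yn-2-one.
- No ring is formed: both benzene rings are bought, and no protecting group is used.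

Assumption: the target has no stereocentre and no stereogenic double bond, so it is one achiral compound and no stereocontrol is needed.

**Route**

Step 1
Reactants: 1 4-iodophenol; 2 hex-5-yn-2-one
Product: 3 6-(4-hydroxyphenyl)hex-5-yn-2-one
Conditions: PdCl2(PPh3)2 (2 mol%), CuI (4 mol%), Et3N (3 equiv), THF, rt, Ar
Reagents that add atoms: none
Why: Sonogashira coupling; the aryl iodide undergoes oxidative addition at rt, so the free phenol and the methyl ketone are tolerated and the C7–aryl bond forms without protection.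

Step 2
Reactants: 3 6-(4-hydroxyphenyl)hex-5-yn-2-one; 4 syringaldehyde (4-hydroxy-3,5-dimethoxybenzaldehyde)
Product: 5 (E)-1-(4-hydroxy-3,5-dimethoxyphenyl)-7-(4-hydroxyphenyl)hept-1-en-6-yn-3-one
Conditions: pyrrolidine (1.2 equiv), AcOH (1.2 equiv), THF, rt to 45 °C
Reagents that add atoms: none
Why: Amine-mediated Claisen–Schmidt (crossed aldol) condensation; pyrrolidine forms the less substituted enamine at the methyl group of 3 and the iminium of 4, both free phenols are tolerated, and E1cB loss of water gives the conjugated E-enone (no stereocentre is made).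

Step 3
Reactants: 5 (E)-1-(4-hydroxy-3,5-dimethoxyphenyl)-7-(4-hydroxyphenyl)hept-1-en-6-yn-3-one
Product: 6 1-(4-hydroxy-3,5-dimethoxyphenyl)-7-(4-hydroxyphenyl)heptan-3-one
Conditions: H2 (1 atm), 10% Pd/C, EtOAc–MeOH, rt
Reagents that add atoms: none
Why: Heterogeneous catalytic hydrogenation; the aryl alkyne and the enone C=C take up three H2 far faster than the dialkyl ketone or the arenes, and nothing in 5 is hydrogenolysable.

Step 4
Reactants: 6 1-(4-hydroxy-3,5-dimethoxyphenyl)-7-(4-hydroxyphenyl)heptan-3-one
Product: 9 7-(3,4-dihydroxyphenyl)-1-(4-hydroxy-3,5-dimethoxyphenyl)heptan-3-one, via bis-O-Bpin borate ester 7 (not isolated), via ortho-C-Bpin boronate 8 (not isolated)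
Conditions: (i) HBpin (2.1 equiv), [Ir(OMe)(cod)]2 (2 mol%), 3,4,7,8-tetramethyl-1,10-phenanthroline (4 mol%), THF, rt, 1 h; (ii) B2pin2 (1.0 equiv), 60 °C; (iii) Me3NO·2H2O (3 equiv), THF, 50 °C; then 1 M HCl, Na2S2O4 work-up
Reagents that add atoms: trimethylamine N-oxide, C[N+](C)(C)[O-]
Why: Proposed new method: a one-flask, sterically gated ortho C–H hydroxylation of one phenol in an unprotected bis-phenol ketone, in which HBpin first turns both ArOH groups into ArO–Bpin esters (loss of H2), the Ir(III) tris(boryl)/phenanthroline catalyst then borylates only a C–H next to the unhindered ArO–Bpin (outer-sphere attraction between the O–Bpin oxygen and the N,N-ligand favours that position, the C–H bonds next to the chain are shielded by its CH2 group, and the syringyl ring has no C–H ortho to oxygen and only doubly flanked C–H bonds elsewhere), and Me3NO finally adds to the C–Bpin boron and triggers a 1,2-aryl shift from B to O that forms the C–O bond without any free electrophilic oxidant, so the easily oxidised syringol ring and the ketone are left alone before hydrolysis frees the three OH groups; the closest known reaction type is the traceless O–Bpin-directed Ir-catalysed ortho C–H borylation of simple monophenols combined with N-oxide oxidation of arylboronates, which has not been shown as a phenol-to-catechol hydroxylation that selects between two phenols beside an enolisable ketone.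

**Compound list**
1 | 4-iodophenol | Oc1ccc(I)cc1 | starting material
2 | hex-5-yn-2-one | CC(=O)CCC#C | starting material
3 | 6-(4-hydroxyphenyl)hex-5-yn-2-one | CC(=O)CCC#Cc1ccc(O)cc1 | intermediate
4 | syringaldehyde (4-hydroxy-3,5-dimethoxybenzaldehyde) | COc1cc(C=O)cc(OC)c1O | starting material
5 | (E)-1-(4-hydroxy-3,5-dimethoxyphenyl)-7-(4-hydroxyphenyl)hept-1-en-6-yn-3-one | COc1cc(/C=C/C(=O)CCC#Cc2ccc(O)cc2)cc(OC)c1O | intermediate
6 | 1-(4-hydroxy-3,5-dimethoxyphenyl)-7-(4-hydroxyphenyl)heptan-3-one | COc1cc(CCC(=O)CCCCc2ccc(O)cc2)cc(OC)c1O | intermediate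
7 | bis-O-Bpin borate ester of 6: 1-[3,5-dimethoxy-4-(pinacolboryloxy)phenyl]-7-[4-(pinacolboryloxy)phenyl]heptan-3-one | COc1cc(CCC(=O)CCCCc2ccc(OB3OC(C)(C)C(C)(C)O3)cc2)cc(OC)c1OB1OC(C)(C)C(C)(C)O1 | intermediate
8 | ortho-C-Bpin boronate: 1-[3,5-dimethoxy-4-(pinacolboryloxy)phenyl]-7-[3-(pinacolboryl)-4-(pinacolboryloxy)phenyl]heptan-3-one | COc1cc(CCC(=O)CCCCc2ccc(OB3OC(C)(C)C(C)(C)O3)c(B4OC(C)(C)C(C)(C)O4)c2)cc(OC)c1OB1OC(C)(C)C(C)(C)O1 | intermediate
9 | 7-(3,4-dihydroxyphenyl)-1-(4-hydroxy-3,5-dimethoxyphenyl)heptan-3-one | COc1cc(CCC(=O)CCCCc2ccc(O)c(O)c2)cc(OC)c1O | target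

**Step count and risks**

Total step count: 4. Longest linear sequence: 4 steps (1 → 3 → 5 → 6 → 9).

Three steps most likely to fail:

1. Step 4 (the proposed new hydroxylation). The likely problems are Ir-mediated hydroboration of the ketone by HBpin, a second borylation at the other ortho position (giving a pyrogallol by-product), and air oxidation of the catechol on work-up. The fallback uses known chemistry only and carries the catechol in masked form. It sets out from 2 and comes back at 9. Compound 2 is coupled under Sonogashira conditions (Pd(PPh3)4, CuI, Et3N, DMF, 80 °C) with 4-bromo-1,2-bis(benzyloxy)benzene F1 to give 6-[3,4-bis(benzyloxy)phenyl]hex-5-yn-2-one F2. F2 is condensed with 4 under the conditions of step 2 to give (E)-7-[3,4-bis(benzyloxy)phenyl]-1-(4-hydroxy-3,5-dimethoxyphenyl)hept-1-en-6-yn-3-one F3. Hydrogenation over Pd/C (H2, EtOAc–MeOH) then reduces the alkene and alkyne and removes both benzyl ethers in the same operation, giving 9 directly.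

2. Step 2 (condensation with two free phenols). The 4-hydroxy aldehyde is a deactivated electrophile, and some reaction at the methylene side of the ketone is possible. The fallback masks the aldehyde phenol at no cost in steps. It sets out from 3 and comes back at 6. Compound 3 is condensed under classical hydroxide Claisen–Schmidt conditions (NaOH, EtOH–H2O, rt) with commercial 4-(benzyloxy)-3,5-dimethoxybenzaldehyde F4 to give (E)-1-[4-(benzyloxy)-3,5-dimethoxyphenyl]-7-(4-hydroxyphenyl)hept-1-en-6-yn-3-one F5. The hydrogenation of step 3 then also cleaves the benzyl ether and delivers 6.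

3. Step 1 (Sonogashira with a γ-alkynyl ketone). The likely problems are Glaser dimerisation of 2 and cycloisomerisation of the alkynyl ketone to a furan. The fallback replaces the alkyne by an alkene. It sets out from 1 and comes back at 6. Compound 1 undergoes a Heck reaction (Pd(OAc)2, Bu4NCl, NaHCO3, DMF, 80 °C) with hex-5-en-2-one F6 to give (E)-6-(4-hydroxyphenyl)hex-5-en-2-one F7. Minor linear double-bond isomers converge on hydrogenation; the small amount of branched isomer is removed at this stage. F7 is condensed with 4 as in step 2 to give (1E,6E)-1-(4-hydroxy-3,5-dimethoxyphenyl)-7-(4-hydroxyphenyl)hepta-1,6-dien-3-one F8, and hydrogenation over Pd/C gives 6.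

**Further compounds**
F1 | step 4 | 4-bromo-1,2-bis(benzyloxy)benzene | Brc1ccc(OCc2ccccc2)c(OCc2ccccc2)c1
F2 | step 4 | 6-[3,4-bis(benzyloxy)phenyl]hex-5-yn-2-one | CC(=O)CCC#Cc1ccc(OCc2ccccc2)c(OCc2ccccc2)c1
F3 | step 4 | (E)-7-[3,4-bis(benzyloxy)phenyl]-1-(4-hydroxy-3,5-dimethoxyphenyl)hept-1-en-6-yn-3-one | COc1cc(/C=C/C(=O)CCC#Cc2ccc(OCc3ccccc3)c(OCc3ccccc3)c2)cc(OC)c1O
F4 | step 2 | 4-(benzyloxy)-3,5-dimethoxybenzaldehyde | COc1cc(C=O)cc(OC)c1OCc1ccccc1
F5 | step 2 | (E)-1-[4-(benzyloxy)-3,5-dimethoxyphenyl]-7-(4-hydroxyphenyl)hept-1-en-6-yn-3-one | COc1cc(/C=C/C(=O)CCC#Cc2ccc(O)cc2)cc(OC)c1OCc1ccccc1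
F6 | step 1 | hex-5-en-2-one | CC(=O)CCC=C
F7 | step 1 | (E)-6-(4-hydroxyphenyl)hex-5-en-2-one | CC(=O)CC/C=C/c1ccc(O)cc1
F8 | step 1 | (1E,6E)-1-(4-hydroxy-3,5-dimethoxyphenyl)-7-(4-hydroxyphenyl)hepta-1,6-dien-3-one | COc1cc(/C=C/C(=O)CC/C=C/c2ccc(O)cc2)cc(OC)c1O
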